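## Retrosynthetic overview

- **Numbering:** the target is 2-methoxy-6,7-dimethyl-8-aryl-1,4-naphthoquinone. Ring A is the quinone ring (C1–C4, C4a, C8a), ring B the benzo ring (C4a, C5–C8, C8a), and ring C the 2,4,5-trimethoxyphenyl group on C8.
- **Feature used:** ring B reads C5–H / C6–Me / C7–Me / C8–aryl. This is a but-2-yne unit (C6, C7) set between two alkyne termini (C5, C8), whose inner carbons C4a and C8a are bridged by C4–C3–C2–C1.
- **Disconnection 1 (redox only):** the quinone goes back to the bis-TBS ether of a 2-methoxytetralin-1,4-diol, which already holds all three ring A oxygens.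
- **Disconnection 2 (key):** cutting C4a–C8a, C5–C6 and C7–C8 gives an aryl-capped octa-1,7-diyne and but-2-yne. Rings A and B form together in one step and ring C arrives on the alkyne terminus, so no biaryl coupling is needed.
- **Disconnection 3:** the diyne comes from ethynyl addition at C4, hydroboration–oxidation of a vinyl group (C3–C4), γ-methoxyallylboration (C1–C2) of the arylpropynal, and a Sonogashira coupling.

Key step: step 9

Assumption: the target has no stereocentre and its C8–C1' axis is unspecified, so the configurations at C1, C2 and C4 and the sense of the axis do not matter; the isomer expected to predominate is drawn, and the C4 epimer and any atropisomers are carried on unseparated.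

## Route

Step 1
Reactants: 1 1-bromo-2,4,5-trimethoxybenzene; 2 propargyl alcohol
Product: 3 3-(2,4,5-trimethoxyphenyl)prop-2-yn-1-ol
Conditions: PdCl2(PhCN)2 (3 mol %), [HP(t-Bu)3]BF4 (6 mol %), CuI (2 mol %), i-Pr2NH, dioxane, rt to 50 °C
Reagents that add atoms: none
Why: Sonogashira coupling: the bulky, electron-rich phosphine lets zerovalent palladium insert into the electron-rich, ortho-methoxylated C–Br bond under mild conditions, and the copper acetylide of 2 is transferred without protection of the hydroxyl group.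

Step 2
Reactants: 3 3-(2,4,5-trimethoxyphenyl)prop-2-yn-1-ol
Product: 4 3-(2,4,5-trimethoxyphenyl)prop-2-ynal
Conditions: activated MnO2 (excess), CH2Cl2, rt
Reagents that add atoms: none
Why: Heterogeneous MnO2 oxidation is selective for activated (here propargylic) alcohols, should stop at the aldehyde and leaves the alkyne and the aryl ethers untouched.

Step 3
Reactants: 4 3-(2,4,5-trimethoxyphenyl)prop-2-ynal; 5 allyl methyl ether
Product: 9 (3R,4R)-4-methoxy-1-(2,4,5-trimethoxyphenyl)hex-5-en-1-yn-3-ol, via (Z)-3-methoxyallyllithium 6 (not isolated), via (Z)-3-methoxyallyldiisopinocampheylborane 7 (not isolated), via borinate ester 8 (not isolated)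
Conditions: 5, s-BuLi, THF, −78 °C; (−)-Ipc2BOMe, −78 °C; BF3·OEt2 then 4, −78 °C; NaOH, H2O2, 0 °C to rt
Reagents that add atoms: none
Why: Brown γ-alkoxyallylboration: lithiation of 5 gives the internally chelated (Z)-anion 6, boron is taken up at its unsubstituted terminus, and the (Z)-allylborane 7 adds to the aldehyde of 4 through a closed chair (Zimmerman–Traxler) transition state, so that the (Z)-geometry sets C1 and C2 syn and the isopinocampheyl groups set the absolute sense (3R,4R expected with the reagent from (+)-α-pinene; the reagent is chosen for its reliability, since both centres are erased later).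

Step 4
Reactants: 9 (3R,4R)-4-methoxy-1-(2,4,5-trimethoxyphenyl)hex-5-en-1-yn-3-ol
Product: 10 (3R,4R)-3-(tert-butyldimethylsilyloxy)-4-methoxy-1-(2,4,5-trimethoxyphenyl)hex-5-en-1-yne
Conditions: TBSCl, imidazole, DMF, rt
Reagents that add atoms: tert-butyldimethylsilyl chloride, CC(C)(C)[Si](C)(C)Cl
Why: Imidazole-promoted silylation of a secondary alcohol, which masks the C1 hydroxyl against the borane, the oxidant and the Grignard reagent to come and touches no stereocentre.

Step 5
Reactants: 10 (3R,4R)-3-(tert-butyldimethylsilyloxy)-4-methoxy-1-(2,4,5-trimethoxyphenyl)hex-5-en-1-yne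
Product: 12 (3R,4R)-4-(tert-butyldimethylsilyloxy)-3-methoxy-6-(2,4,5-trimethoxyphenyl)hex-5-yn-1-ol, via B-alkyl-9-BBN adduct 11 (not isolated)
Conditions: 9-BBN, THF, 0 °C to rt; NaOH, H2O2, 0 °C
Reagents that add atoms: hydrogen peroxide, OO
Why: Hydroboration–oxidation: 9-BBN reacts with a monosubstituted alkene much faster than with an internal alkyne, which here is further shielded by ring C and the silyloxy-bearing carbon, it places boron on the terminal carbon (anti-Markovnikov), and alkaline peroxide then exchanges boron for hydroxyl.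

Step 6
Reactants: 12 (3R,4R)-4-(tert-butyldimethylsilyloxy)-3-methoxy-6-(2,4,5-trimethoxyphenyl)hex-5-yn-1-ol
Product: 13 (3R,4R)-4-(tert-butyldimethylsilyloxy)-3-methoxy-6-(2,4,5-trimethoxyphenyl)hex-5-ynal
Conditions: Dess–Martin periodinane, CH2Cl2, 0 °C to rt
Reagents that add atoms: none
Why: Dess–Martin oxidation works without base and stops at the aldehyde, so the β-methoxy aldehyde is not exposed to conditions that would expel methanol.

Step 7
Reactants: 13 (3R,4R)-4-(tert-butyldimethylsilyloxy)-3-methoxy-6-(2,4,5-trimethoxyphenyl)hex-5-ynal; 14 ethynylmagnesium bromide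
Product: 16 (3R,5R,6R)-6-(tert-butyldimethylsilyloxy)-5-methoxy-8-(2,4,5-trimethoxyphenyl)octa-1,7-diyn-3-ol (3S epimer carried along), via bromomagnesium alkoxide 15 (not isolated)
Conditions: 14 (0.5 M in THF), THF, −78 to −20 °C; sat. aq NH4Cl
Reagents that add atoms: none
Why: Grignard 1,2-addition of a weakly basic acetylide at low temperature outruns enolisation of the aldehyde; the new carbinol centre (C4) is biased only modestly, by 1,3-induction from the β-methoxy group through a magnesium chelate, toward the 1,3-anti isomer drawn, and both epimers are carried on because C4 becomes a carbonyl carbon.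

Step 8
Reactants: 16 (3R,5R,6R)-6-(tert-butyldimethylsilyloxy)-5-methoxy-8-(2,4,5-trimethoxyphenyl)octa-1,7-diyn-3-ol
Product: 17 (3R,4R,6R)-3,6-bis(tert-butyldimethylsilyloxy)-4-methoxy-1-(2,4,5-trimethoxyphenyl)octa-1,7-diyne
Conditions: TBSCl, imidazole, DMF, rt
Reagents that add atoms: tert-butyldimethylsilyl chloride, CC(C)(C)[Si](C)(C)Cl
Why: Imidazole-promoted silylation of the second propargylic alcohol removes the free hydroxyl next to the terminal alkyne, which could otherwise bind rhodium or isomerise to an enone in the key step.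

Step 9
Reactants: 17 (3R,4R,6R)-3,6-bis(tert-butyldimethylsilyloxy)-4-methoxy-1-(2,4,5-trimethoxyphenyl)octa-1,7-diyne; 18 but-2-yne
Product: 19 (1R,2R,4R)-1,4-bis(tert-butyldimethylsilyloxy)-2-methoxy-6,7-dimethyl-8-(2,4,5-trimethoxyphenyl)-1,2,3,4-tetrahydronaphthalene (1,2-trans and 1,4-cis as drawn)
Conditions: RhCl(PPh3)3 (10 mol %), 18 (20 equiv), PhMe–EtOH 4:1 (0.01 M in 17), sealed tube, 80 °C
Reagents that add atoms: none
Why: RhCl(PPh3)3 sheds PPh3, the monovalent rhodium fragment binds both triple bonds of 17 and couples them oxidatively to a bicyclic rhodacyclopentadiene of trivalent rhodium, 18 then coordinates and inserts, and reductive elimination releases 19 and returns monovalent rhodium. The closest known reaction type is the rhodium-catalysed, partially intramolecular (2+2+2) alkyne cyclotrimerisation of 1,6- and 1,7-diynes with monoalkynes, which is established for propargylic ethers and for aryl-capped diyne termini. Ring A closes as a six-membered carbocycle in the oxidative coupling, through the C4a–C8a bond between the two inner alkyne carbons held together by the C4–C3–C2–C1 tether, and ring B closes as the new benzene ring when C5–C6 and C7–C8 are made to the two carbons of 18. No sp3 stereocentre is created and C1, C2 and C4 are spectators; the only new stereogenic element is the hindered C8–C1' axis, which is not controlled and need not be, since all isomers converge on the one constitution of the target. The step needs chemoselectivity for diyne-plus-monoalkyne over self-reaction of 17 and over trimerisation of 18: the tether makes the first C–C coupling intramolecular, high dilution of 17 beside a large excess of 18 lets the rhodacycle meet 18 first, and the unactivated internal alkyne 18 homotrimerises only slowly at this catalyst. Regioselectivity is not at stake because 18 is symmetrical, so the methyl groups can only end up on C6 and C7 and ring C only on C8.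

Step 10
Reactants: 19 (1R,2R,4R)-1,4-bis(tert-butyldimethylsilyloxy)-2-methoxy-6,7-dimethyl-8-(2,4,5-trimethoxyphenyl)-1,2,3,4-tetrahydronaphthalene
Product: 20 (1R,2R,4R)-2-methoxy-6,7-dimethyl-8-(2,4,5-trimethoxyphenyl)-1,2,3,4-tetrahydronaphthalene-1,4-diol
Conditions: TBAF, THF, rt to 45 °C
Reagents that add atoms: none
Why: Fluoride-induced desilylation, driven by the strong Si–F bond, frees both benzylic alcohols under non-acidic conditions, so neither benzylic C–O bond ionises; gentle warming answers the crowding of the C1 silyl ether by ring C.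

Step 11
Reactants: 20 (1R,2R,4R)-2-methoxy-6,7-dimethyl-8-(2,4,5-trimethoxyphenyl)-1,2,3,4-tetrahydronaphthalene-1,4-diol
Product: 21 (2R)-2-methoxy-6,7-dimethyl-8-(2,4,5-trimethoxyphenyl)-2,3-dihydronaphthalene-1,4-dione (used crude)
Conditions: Dess–Martin periodinane (2.5 equiv), CH2Cl2, 0 °C to rt
Reagents that add atoms: none
Why: Dess–Martin oxidation of both secondary benzylic alcohols under mild, base-free conditions should give the tetralin-1,4-dione, a class of diketo tautomers of naphthalene-1,4-diols that is known to be isolable, and it merges the C4 epimers.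

Step 12
Reactants: 21 (2R)-2-methoxy-6,7-dimethyl-8-(2,4,5-trimethoxyphenyl)-2,3-dihydronaphthalene-1,4-dione
Product: 23 2-methoxy-6,7-dimethyl-8-(2,4,5-trimethoxyphenyl)naphthalene-1,4-dione (target), via naphthalene-1,4-diol 22 (not isolated)
Conditions: SiO2, AcOH (cat.), CH2Cl2, air, rt
Reagents that add atoms: none
Why: Acid-catalysed keto–enol tautomerisation turns the dione into its aromatic tautomer 22 through neutral enols, so that no enolate builds up from which the C2 methoxy group could leave by E1cB, and the very electron-rich 2-methoxynaphthalene-1,4-diol is drained irreversibly by autoxidation with O2 to the quinone, which also erases the last stereocentre (C2).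

## Compound list

1 | 1-bromo-2,4,5-trimethoxybenzene | COc1cc(OC)c(Br)cc1OC | starting material
2 | propargyl alcohol | C#CCO | starting material
3 | 3-(2,4,5-trimethoxyphenyl)prop-2-yn-1-ol | OCC#Cc1cc(OC)c(OC)cc1OC | intermediate
4 | 3-(2,4,5-trimethoxyphenyl)prop-2-ynal | O=CC#Cc1cc(OC)c(OC)cc1OC | intermediate
5 | allyl methyl ether | C=CCOC | starting material
6 | (Z)-3-methoxyallyllithium | CO/C=C\C[Li] | intermediate
7 | [(Z)-3-methoxyallyl]diisopinocampheylborane (Ipc groups from (+)-α-pinene) | CO/C=C\CB([C@@H]1C[C@@H]2C[C@H]([C@H]1C)C2(C)C)[C@@H]1C[C@@H]2C[C@H]([C@H]1C)C2(C)C | intermediate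
8 | diisopinocampheylborinate ester of 9 | C=C[C@@H](OC)[C@H](OB([C@@H]1C[C@@H]2C[C@H]([C@H]1C)C2(C)C)[C@@H]1C[C@@H]2C[C@H]([C@H]1C)C2(C)C)C#Cc1cc(OC)c(OC)cc1OC | intermediate
9 | (3R,4R)-4-methoxy-1-(2,4,5-trimethoxyphenyl)hex-5-en-1-yn-3-ol | C=C[C@@H](OC)[C@H](O)C#Cc1cc(OC)c(OC)cc1OC | intermediate
10 | (3R,4R)-3-(tert-butyldimethylsilyloxy)-4-methoxy-1-(2,4,5-trimethoxyphenyl)hex-5-en-1-yne | C=C[C@@H](OC)[C@H](O[Si](C)(C)C(C)(C)C)C#Cc1cc(OC)c(OC)cc1OC | intermediate
11 | B-alkyl-9-BBN adduct of 10 (boron on the terminal carbon) | C1CC2CCCC(C1)B2CC[C@@H](OC)[C@H](O[Si](C)(C)C(C)(C)C)C#Cc1cc(OC)c(OC)cc1OC | intermediate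
12 | (3R,4R)-4-(tert-butyldimethylsilyloxy)-3-methoxy-6-(2,4,5-trimethoxyphenyl)hex-5-yn-1-ol | OCC[C@@H](OC)[C@H](O[Si](C)(C)C(C)(C)C)C#Cc1cc(OC)c(OC)cc1OC | intermediate
13 | (3R,4R)-4-(tert-butyldimethylsilyloxy)-3-methoxy-6-(2,4,5-trimethoxyphenyl)hex-5-ynal | O=CC[C@@H](OC)[C@H](O[Si](C)(C)C(C)(C)C)C#Cc1cc(OC)c(OC)cc1OC | intermediate
14 | ethynylmagnesium bromide | C#C[Mg]Br | starting material
15 | bromomagnesium alkoxide of 16 | C#C[C@H](O[Mg]Br)C[C@@H](OC)[C@H](O[Si](C)(C)C(C)(C)C)C#Cc1cc(OC)c(OC)cc1OC | intermediate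
16 | (3R,5R,6R)-6-(tert-butyldimethylsilyloxy)-5-methoxy-8-(2,4,5-trimethoxyphenyl)octa-1,7-diyn-3-ol (3S epimer carried along) | C#C[C@H](O)C[C@@H](OC)[C@H](O[Si](C)(C)C(C)(C)C)C#Cc1cc(OC)c(OC)cc1OC | intermediate
17 | (3R,4R,6R)-3,6-bis(tert-butyldimethylsilyloxy)-4-methoxy-1-(2,4,5-trimethoxyphenyl)octa-1,7-diyne | C#C[C@H](O[Si](C)(C)C(C)(C)C)C[C@@H](OC)[C@H](O[Si](C)(C)C(C)(C)C)C#Cc1cc(OC)c(OC)cc1OC | intermediate
18 | but-2-yne | CC#CC | starting material
19 | (1R,2R,4R)-1,4-bis(tert-butyldimethylsilyloxy)-2-methoxy-6,7-dimethyl-8-(2,4,5-trimethoxyphenyl)-1,2,3,4-tetrahydronaphthalene | c12cc(C)c(C)c(-c3cc(OC)c(OC)cc3OC)c1[C@@H](O[Si](C)(C)C(C)(C)C)[C@H](OC)C[C@H]2O[Si](C)(C)C(C)(C)C | intermediate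
20 | (1R,2R,4R)-2-methoxy-6,7-dimethyl-8-(2,4,5-trimethoxyphenyl)-1,2,3,4-tetrahydronaphthalene-1,4-diol | c12cc(C)c(C)c(-c3cc(OC)c(OC)cc3OC)c1[C@@H](O)[C@H](OC)C[C@H]2O | intermediate
21 | (2R)-2-methoxy-6,7-dimethyl-8-(2,4,5-trimethoxyphenyl)-2,3-dihydronaphthalene-1,4-dione (C2 configurationally labile) | c12cc(C)c(C)c(-c3cc(OC)c(OC)cc3OC)c1C(=O)[C@H](OC)CC2=O | intermediate
22 | 2-methoxy-6,7-dimethyl-8-(2,4,5-trimethoxyphenyl)naphthalene-1,4-diol | COc1cc(O)c2cc(C)c(C)c(-c3cc(OC)c(OC)cc3OC)c2c1O | intermediate
23 | 2-methoxy-6,7-dimethyl-8-(2,4,5-trimethoxyphenyl)naphthalene-1,4-dione | COC1=CC(=O)c2cc(C)c(C)c(-c3cc(OC)c(OC)cc3OC)c2C1=O | target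

## Step count

Total step count: 12. Longest linear sequence: 12 steps, from 1 (or 2) to 23.

## Steps most likely to fail

**Step 9.** The rhodacycle may be captured only slowly by the unactivated, weakly binding and volatile alkyne at the crowded, aryl-bearing terminus. Self-reaction of the diyne through its terminal alkyne (dimerisation, oligomerisation) would then take over. The fallback sets out from 17 and returns at 19. It no longer brings in the methyl groups directly but as oxygenated carbons that are reduced afterwards. But-2-yne-1,4-diol is a non-volatile internal alkyne whose hydroxyl groups bind rhodium, and it is among the best-behaved partners of RhCl(PPh3)3 in ethanol. It is cyclised with 17 to the 6,7-bis(hydroxymethyl)tetralin F1. MsCl and Et3N followed by LiCl in DMF convert this into the 6,7-bis(chloromethyl)tetralin F2. LiBHEt3 in THF then replaces both benzylic chlorides by hydride, which the silyl ethers survive, to give 19.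

**Step 12.** Methanol may be lost from C2 by β-elimination through the C3–C4 enol or enolate, in competition with the second enolisation, which would erase the C2 oxygen for good. The fallback sets out from 20 and returns at 23. It never places a ketone at C4 while C2 is still sp3. The less crowded C4 hydroxyl of 20 is silylated selectively (TBSCl, 1 equiv, imidazole, 0 °C) to give the C4 mono-TBS ether F3, because the C1 hydroxyl is shielded by ring C. Dess–Martin oxidation gives the 2-methoxy-1-tetralone F4, in which no leaving group sits β to the carbonyl. p-TsOH in warm toluene removes the silyl group, dehydrates at benzylic C4 and lets the dienone tautomerise to the 2-methoxy-1-naphthol F5. Teuber oxidation with (KSO3)2NO in buffered aqueous acetone then oxidises the free para position C4 to give 23.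

**Step 5.** Chemoselectivity may be incomplete, with the borane also adding to the arylalkyne, because the allylic methoxy group slows the alkene. The fallback sets out from 10 and returns at 13. It uses no borane. Lemieux–Johnson cleavage (OsO4 cat., NaIO4, 2,6-lutidine, dioxane–water) attacks the alkene far faster than the alkyne and gives the α-methoxy aldehyde F6. Wittig reaction with Ph3P=CHOMe (from the phosphonium chloride and KHMDS) restores the missing carbon as the methyl enol ether F7. Brief hydrolysis with dilute aqueous HCl in THF at 0 °C then gives aldehyde 13.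

## Further compounds

F1 | step 9 | (1R,2R,4R)-1,4-bis(tert-butyldimethylsilyloxy)-6,7-bis(hydroxymethyl)-2-methoxy-8-(2,4,5-trimethoxyphenyl)-1,2,3,4-tetrahydronaphthalene | c12cc(CO)c(CO)c(-c3cc(OC)c(OC)cc3OC)c1[C@@H](O[Si](C)(C)C(C)(C)C)[C@H](OC)C[C@H]2O[Si](C)(C)C(C)(C)C
F2 | step 9 | (1R,2R,4R)-1,4-bis(tert-butyldimethylsilyloxy)-6,7-bis(chloromethyl)-2-methoxy-8-(2,4,5-trimethoxyphenyl)-1,2,3,4-tetrahydronaphthalene | c12cc(CCl)c(CCl)c(-c3cc(OC)c(OC)cc3OC)c1[C@@H](O[Si](C)(C)C(C)(C)C)[C@H](OC)C[C@H]2O[Si](C)(C)C(C)(C)C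
F3 | step 12 | (1R,2R,4R)-4-(tert-butyldimethylsilyloxy)-2-methoxy-6,7-dimethyl-8-(2,4,5-trimethoxyphenyl)-1,2,3,4-tetrahydronaphthalen-1-ol | c12cc(C)c(C)c(-c3cc(OC)c(OC)cc3OC)c1[C@@H](O)[C@H](OC)C[C@H]2O[Si](C)(C)C(C)(C)C
F4 | step 12 | (2R,4R)-4-(tert-butyldimethylsilyloxy)-2-methoxy-6,7-dimethyl-8-(2,4,5-trimethoxyphenyl)-3,4-dihydronaphthalen-1(2H)-one | c12cc(C)c(C)c(-c3cc(OC)c(OC)cc3OC)c1C(=O)[C@H](OC)C[C@H]2O[Si](C)(C)C(C)(C)C
F5 | step 12 | 2-methoxy-6,7-dimethyl-8-(2,4,5-trimethoxyphenyl)naphthalen-1-ol | COc1ccc2cc(C)c(C)c(-c3cc(OC)c(OC)cc3OC)c2c1O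
F6 | step 5 | (2S,3R)-3-(tert-butyldimethylsilyloxy)-2-methoxy-5-(2,4,5-trimethoxyphenyl)pent-4-ynal | O=C[C@@H](OC)[C@H](O[Si](C)(C)C(C)(C)C)C#Cc1cc(OC)c(OC)cc1OC
F7 | step 5 | (3R,4R)-4-(tert-butyldimethylsilyloxy)-1,3-dimethoxy-6-(2,4,5-trimethoxyphenyl)hex-1-en-5-yne (E/Z mixture) | COC=C[C@@H](OC)[C@H](O[Si](C)(C)C(C)(C)C)C#Cc1cc(OC)c(OC)cc1OC
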